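(The runs were computed on assumed constants, and the scatter is random.)

The two last readings, near 81.6% of starting material left at 15.0 min, give 0.0136 min⁻¹ for the log-loss rate λ, the slope of minus the logarithm of the fraction of starting material left. We work with this fraction because the percent curves of the two runs coincide, so λ, itself a reading with scatter, does not visibly depend on the charge between those runs. Of what has gone, 90.8% was read as target.

| flask | starting material | reagent in the second phase | protic impurity | remark | time | volume of the second phase over the first |
|---|---|---|---|---|---|---|
| Tuesday's | 5 mM | 15 mM | 10 mM | run made earlier |  |  |
| Saturday's | 7.5 mM | 15 mM | 10 mM | run made earlier |  |  |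
| flask | 10 mM | 15.0 mM | 10.0 mM |  | 25 min | 0.25 |

| run | time / min | target / % | starting material / % |
|---|---|---|---|
| Tuesday's | 1.33 | 1.1 | 98.3 |
| Tuesday's | 2.00 | 2.6 | 97.3 |
| Tuesday's | 3.00 | 4.7 | 95.6 |
| Tuesday's | 5.00 | 6.3 | 93.1 |
| Tuesday's | 10.0 | 11.3 | 87.1 |
| Tuesday's | 15.0 | 17.2 | 81.4 |
| Saturday's | 1.00 | 1.0 | 99.8 |
| Saturday's | 3.00 | 3.4 | 95.9 |
| Saturday's | 5.00 | 7.2 | 93.1 |
| Saturday's | 8.00 | 9.9 | 89.7 |
| Saturday's | 12.0 | 13.4 | 84.9 |
| Saturday's | 15.0 | 16.2 | 81.8 |

(standard deviation of a reading: 0.5 percentage points)

* how much target there is at 25 min, in percent of the starting material charged
* the change that raises the amount of target at 25 min, in percent of the starting material charged most ("none" if none brings more than 2 percentage points) (south / south-west / none)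
* amount of target at 25 min, in percent of the starting material charged, after south

- south: doubling the amount of reagent in the second phase, all else as stated
- south-west: doubling the transfer coefficient of the reagent in the second phase, all else as stated

- in the second phase: reagent in the second phase; everything else is in the first
- charges count per volume of the first phase; a concentration in a rate is the amount of a species over the volume of its own phase; every rate counts per litre of the first phase
- the earlier runs hold the two phases in the same ratio of volumes as the flask asked about

If λ holds to the asked time, this flask has 26.1% of target, our ceiling. For a floor we let the protic impurity take its whole charge at once and each reacted starting material take one reagent, which scales λ with the mean of the reagent left. One pass gives 19.5%, and feeding that loss back gives 21.2%; the passes alternate about their limit, so we take the third, 20.8%, as our floor. For south we expect a gain, and doubling λ with the charge gives 44.7%, an estimate and not a bound; no run varies the transfer coefficient, so we lean to south on the reagent's charge.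

The forecast gives 24%, under our ceiling and over our floor, chooses south, and puts 58% after it, more than our south estimate, on the ground that “Doubling the reagent leaves 20 mM active”.

The flask gives 22.0% of target, and south is best with 9.2 percentage points against 2.3 points, reaching 31.3%.

    reagent in the reaction phase ⇌ reagent in the second phase, rate k1*([reagent in the reaction phase] - [reagent in the second phase]/K1) per volume of the first phase (partition coefficient = 96.0, kL = 0.0230 s⁻¹)
    starting material + reagent in the reaction phase → target (k = 0.810 M⁻¹ s⁻¹)
    reagent in the reaction phase + target → over-reaction product (k = 0.680 M⁻¹ s⁻¹)
    reagent in the reaction phase + protic impurity → quenched reagent (k = 0.450 M⁻¹ s⁻¹)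
    2 reagent in the reaction phase → self-condensation product (k = 17.0 M⁻¹ s⁻¹)

At 9.78 min the reagent in the reaction phase has a half-life of 1.6 min by the target step, far shorter than the 57 min of the starting material by that step, and that reagent is made at 0.983 of the rate at which it is used. Read as a pseudo-first-order constant, the log-loss rate of this flask is the target step's constant times c(reagent in the reaction phase), 0.0115 min⁻¹ at 12.5 min; its mean from the fraction left at the asked time is 0.0115 min⁻¹.

On the same flask stopped at 6.0 min, λ and the share give 7.12% of target. The computed flask holds 7.43%, with 92% of the starting material left.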